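The product tells us how far the flask has gone: the sum of the two products, and the excess of left-handed over right-handed in it.

| setting | cedar | birch | Tuesday's | Monday's |
|---|---|---|---|---|
| left-handed substrate | 11 mM | 11 mM | 11 mM | 11 mM |
| right-handed substrate | 11 mM | 11 mM | 11 mM | 11 mM |
| partner | 7.7 mM | 38 mM | 6.60 mM | 25.0 mM |
| protic impurity | 3.3 mM | 3.3 mM | 3.30 mM | 3.30 mM |
| free catalyst | 0.18 mM | 0.18 mM | 0.18 mM | 0.18 mM |
| stray impurity | 55 µM | 55 µM | 55 µM | 55 µM |
| remark | run made earlier | run made earlier |  |  |
| time |  |  | 12 h | 12 h |

- cedar (time / h: left-handed product / %, right-handed product / %, left-handed substrate / %): 1.00: 3.4, 0.7, 45.7; 1.50: 5.6, 1.1, 45.7; 2.50: 6.6, 0.7, 44.0; 4.00: 8.4, 2.3, 41.4; 8.00: 11.7, 2.6, 37.5; 12.0: 14.2, 3.0, 35.8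
- birch (time / h: left-handed product / %, right-handed product / %, left-handed substrate / %): 1.00: 18.0, 3.5, 31.0; 1.50: 23.7, 5.1, 25.9; 2.50: 32.4, 7.6, 17.5; 4.00: 39.7, 11.8, 10.7; 8.00: 46.5, 20.1, 3.3; 12.0: 49.5, 24.3, 1.6

(standard deviation of a reading: 0.5 percentage points)

- free catalyst is single-handed; left-handed substrate and right-handed substrate are mirror images of each other, charged as a racemate, each of them at the stated concentration
- an excess is the difference of the two amounts in percent of their sum
- an excess is below zero if the other one leads

* which one finishes higher in excess of left-handed product over right-handed product in the product ("neither" within 2 percentage points) (Tuesday's / Monday's / neither)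
* excess of left-handed product over right-handed product in the product at the end, Tuesday's
* excess of left-handed product over right-handed product in the product at the end, Monday's

Cedar looks nearly the same as Tuesday's, and its product slows early: at 12.0 h its products sum to 17.2% of the substrate, or 3.78 mM, from 7.7 mM of partner. We read this as the protic impurity taking partner mole for mole. Call U the partner charged less the protic impurity charged: 4.40 mM in cedar, 3.30 mM in Tuesday's. This usable partner is the quantity to carry.

By 12.0 h cedar has turned 86.0% of its U into product, as far as the readings show. With the same substrate charge, we take that share for Tuesday's, which gives product of 12.9%. Birch at 4.00 h gives a reading of the selectivity factor s, the ratio of the logarithms of what remains of each substrate: 5.73. On that reading the first product formed has an excess of 70.3%. Replacing each substrate curve by its mean lowers the ratio of the products in Tuesday's to 5.20, an excess of 67.7%.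

Monday's has 21.7 mM of U, and we scale it from birch, whose mean usable partner up to 4.00 h we reckon at 29.0 mM. Taking the mean in Monday's at 66.7% of U and scaling birch's logarithm for the left-handed substrate by mean partner times time gives 2.30. That means product of 61.6% and an excess of 46.2%. So we expect Tuesday's to end higher, because we reckon less product for it.

The forecast says Tuesday's, with 66% and 47%, on the ground that “the excess falls only because conversion rises”. Our Tuesday's figure lies above its figure, and our Monday's figure below.

The flasks give Tuesday's: 67.3% for Tuesday's and 47.7% for Monday's.

    partner + free catalyst + left-handed substrate → free catalyst + left-handed product (k = 31.0 L² mol⁻² s⁻¹)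
    free catalyst + stray impurity → spent catalyst B (k = 440 L mol⁻¹ s⁻¹)
    partner + protic impurity → quenched reagent (k = 0.180 L mol⁻¹ s⁻¹)
    free catalyst → spent catalyst A (k = 1.80 × 10⁻⁷ s⁻¹)
    partner + free catalyst + right-handed substrate → free catalyst + right-handed product (k = 5.50 L² mol⁻² s⁻¹)

Tuesday's at 120 h holds products summing to 15.0% of the substrate, where U allows 15.0%. The neighbour of Tuesday's charged with 16 mM of partner has 12.7 mM of U. The Monday reckoning gives it a logarithm of 1.35 and an excess of 55.8%. That flask ends at 58.2%.

The readings were generated by integration with made-up constants, and the scatter is random.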